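Everything rests on the trans ring-fusion bond C6–C10, which the five-membered ring (C6–C7–C8–C9–C10) shares with the seven-membered ring (C1–C6 plus C10) and which lies between the C5 ketone, quaternary C6 and carbinol C9. With C6 tied to C1 rather than to C10 the bicycle becomes a cis-decalin with the carbon pattern of (S)-Wieland–Miescher ketone. Forward, one semipinacol 1,2-shift of C6 from carbinol C1 to sulfonate carbon C10 forms C6–C10, cleaves C1–C6, shrinks one cyclohexane, enlarges the other, creates the C1 ketone and fixes C10. Its precursor carries β-oxygen on C1, C9 and C10: free C1–OH, equatorial C10 mesylate, silyl-capped O9; C5 travels as an equatorial silyl ether.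

Key step: step 7

Numbering used for every compound: the seven-membered ring is C1(O)–C2–C3–C4–C5–C6–C10 and the five-membered ring is C6–C7–C8–C9–C10. The decalins keep the same labels, with ring A = C1–C10–C9–C8–C7–C6 and ring B = C1–C2–C3–C4–C5–C6. β is the face of the C6 methyl group and α is the opposite face. In this numbering the target is 1S,6S,9R,10S.

Remark on the precursor, O9: an equatorial leaving group on C10 is antiperiplanar to C9–C8 as well as to C1–C6. C1 and C9 carry no hydrogen, so no hydride shift is possible. The real competitor is a C8 shift pushed by a free O9, which would contract ring A to an isobutyryl cyclopentane. O9 is therefore silylated, and this also shuts off retro-aldol cleavage of the product.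

Remark on the precursor, C5: in the reactive chair C5 is axial on ring A. A C5 ketal would then hold one oxygen over ring A, about as close to the rear of C10 as C6 itself. That brings strain, possible oxygen participation and Lewis-acid lability. C5 is therefore carried as the equatorial β-silyl ether, which points its hydrogen inward, and it is oxidised late.

Assumption: C3 of compound 20 is left undefined because step 13 erases it.

Step 1
Reactants: 1 (S)-Wieland–Miescher ketone
Product: 2 (4aS,5S)-5-hydroxy-4a-methyl-4,4a,5,6,7,8-hexahydronaphthalen-2(3H)-one (C5 β-OH equatorial and cis to the C6 methyl; C9 enone intact)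
Conditions: NaBH4 (0.3 equiv), EtOH, 0 °C
Reagents that add atoms: none
Why: Chemoselective NaBH4 reduction, because the saturated C5 ketone is more electrophilic than the conjugated C9 ketone; hydride enters C5 from the α-face, opposite the axial β-methyl on C6, and so sets the equatorial β-alcohol, a stereocentre that only serves as a placeholder and is erased in step 11.

Step 2
Reactants: 2 C5 β-hydroxy enone
Product: 3 C5 β-tert-butyldimethylsilyl ether of 2
Conditions: TBSCl, imidazole, DMF, 35 °C
Reagents that add atoms: tert-butyldimethylsilyl chloride, CC(C)(C)[Si](C)(C)Cl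
Why: Imidazole-promoted silylation of the only hydroxyl touches no stereocentre and gives a C5 spectator that survives organometallics, OsO4 and aluminium Lewis acids and that later presents a hydrogen, not an oxygen, to ring A.

Step 3
Reactants: 3 C5 β-OTBS enone; 4 isopropylmagnesium chloride
Product: 6 tertiary allylic alcohol (C9 β-OH; C9 α-isopropyl; C1=C10; C5 β-OTBS), via isopropylcerium dichloride 5 (not isolated)
Conditions: CeCl3 (anhydrous), 4, THF, 0 °C; then 3, −78 → 0 °C; sat. aq. NH4Cl
Reagents that add atoms: none
Why: 1,2-Addition of an organocerium reagent, whose low basicity and high oxophilicity suppress enolisation, β-hydride reduction and conjugate addition; the nucleophile takes the axial trajectory of the enone half-chair on the α-face, away from the β-methyl on C6, so the new C9 hydroxyl ends β, and any C9 epimer is removed by chromatography.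

Step 4
Reactants: 6 tertiary allylic alcohol
Product: 8 cis-decalin C1,C9,C10-triol (all three hydroxyls β; C5 β-OTBS), via chelated osmate ester 7 (not isolated)
Conditions: OsO4 (1.05 equiv), TMEDA (1.1 equiv), CH2Cl2, −78 → −20 °C; then aq. Na2SO3, THF, 60 °C
Reagents that add atoms: osmium tetroxide, O=[Os](=O)(=O)=O
Why: Hydrogen-bond-directed dihydroxylation: the OsO4–TMEDA adduct accepts a hydrogen bond from the β-hydroxyl on C9 and adds suprafacially to the β-face of C1=C10 against the steric bias of the angular methyl, which sets C1–OH and C10–OH cis to each other and to O9 and makes the ring fusion cis, before sulfite releases the triol from the hexavalent osmium chelate 7.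

Step 5
Reactants: 8 C1,C9,C10-triol
Product: 9 C10 β-mesylate of 8 (C1 and C9 hydroxyls free)
Conditions: MsCl (1.2 equiv), Et3N, CH2Cl2, −20 °C
Reagents that add atoms: methanesulfonyl chloride, CS(=O)(=O)Cl
Why: Sulfonylation through sulfene picks the only secondary hydroxyl while the two tertiary ones stay free at low temperature, and the C10–O bond is not touched, so the β (equatorial) configuration is kept.

Step 6
Reactants: 9 C1,C9-diol C10-mesylate
Product: 10 C9 O-triethylsilyl ether of 9 (C1–OH free)
Conditions: TESOTf (1.1 equiv), 2,6-lutidine, CH2Cl2, −78 → −40 °C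
Reagents that add atoms: triethylsilyl trifluoromethanesulfonate, CC[Si](CC)(CC)OS(=O)(=O)C(F)(F)F
Why: Silylation under steric control: O9 is flanked by an isopropyl group and a CH2 whereas ring-fusion O1 abuts quaternary C6, and once O9 is silylated its 1,3-diaxial bulk shields O1 further, so one equivalent of reagent should cap O9 only, and any mis-silylated material can be returned to 9 with fluoride.

Step 7
Reactants: 10 C9-OTES C1-hydroxy C10-mesylate cis-decalin
Product: 13 trans-fused hydroazulen-1-one (free C9 β-carbinol; C9 α-isopropyl; H10 α; C6 β-methyl; C5 β-OTBS), via aluminium alkoxide 11 (not isolated), via silyl ether ketone 12 (not isolated)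
Conditions: Et2AlCl (2 equiv), CH2Cl2, −78 → −20 °C; aq. potassium sodium tartrate; crude 12, HF·pyridine, pyridine, THF, 0 °C
Reagents that add atoms: none
Why: Et2AlCl converts the only free hydroxyl (O1) into aluminium alkoxide 11, whose metal also binds the gauche mesylate, so electron push from O1 and pull on the leaving group move the C1–C6 σ-bond onto C10 while C10–O breaks and C1 becomes the carbonyl carbon. The closest known reaction type is the organoaluminium-promoted semipinacol rearrangement of 2-sulfonyloxy alcohols, the same 1,2-shift that turns decalin-1,2-diol monosulfonates into hydroazulenones. The five-membered ring C6–C7–C8–C9–C10 is closed by contraction of ring A (C1 is expelled from it) and the seven-membered ring C1–C2–C3–C4–C5–C6–C10 by one-carbon enlargement of ring B (C10 is inserted between C1 and C6), both through the single new bond C6–C10. C10 is the only new stereocentre: C6 arrives anti to the departing β-mesylate (inversion), leaving H10 α and therefore trans to the β-methyl on C6, which migrates with retention. The step needs C6 to move rather than C8, C2 or isopropyl: in the chair with isopropyl equatorial and C5–H, not an oxygen, pointing over ring A the mesylate is equatorial and antiperiplanar only to C1–C6 and C9–C8, and of these only C1–C6 has a metal alkoxide behind it because O9 is a silyl ether. The same cap blocks retro-aldol opening of C9–C10 until buffered HF·pyridine, which leaves the hindered C5 silyl ether alone, frees 13 under non-basic conditions that cannot epimerise C10.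

Step 8
Reactants: 13 β-hydroxy ketone
Product: 14 C1 α-alcohol (1S) anti to the C9 β-carbinol; C5 β-OTBS
Conditions: Me4NBH(OAc)3 (5 equiv), MeCN/AcOH (1:1), −20 °C
Reagents that add atoms: none
Why: Evans–Saksena hydroxyl-directed reduction: acetate exchange binds boron to the β-oriented O9 and hydride is passed through a six-membered transition state to the β-face of C1=O, the face that the C6 methyl closes to external hydride, which gives the pseudo-equatorial α-alcohol (1S), anti to O9.

Step 9
Reactants: 14 C1,C9-diol; 15 3,4-dimethoxybenzoyl chloride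
Product: 16 C1 α-(3,4-dimethoxybenzoate) of 14 (C9–OH free; C5 β-OTBS)
Conditions: 15 (1.5 equiv), DMAP, Et3N, CH2Cl2, 0 → 23 °C
Reagents that add atoms: none
Why: DMAP-catalysed acylation (nucleophilic catalysis) reaches the secondary C1 hydroxyl only, the isopropyl-flanked tertiary C9 hydroxyl being inert under these conditions, and proceeds with retention because the C1–O bond is not broken.

Step 10
Reactants: 16 C1 veratrate C5 silyl ether
Product: 17 C5 β-alcohol of the C1 veratrate
Conditions: 48% aq. HF, MeCN, 23 °C
Reagents that add atoms: none
Why: Fluoride-driven cleavage of the hindered neopentyl-type silyl ether under mildly acidic conditions that leave the aryl ester and the tertiary carbinol untouched; no stereocentre of the target is involved.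

Step 11
Reactants: 17 C5 alcohol
Product: 19 C3=C4 en-5-one of the C1 veratrate, via saturated ketone 18 (not isolated)
Conditions: IBX (2.5 equiv), DMSO/fluorobenzene, 23 → 65 °C
Reagents that add atoms: none
Why: IBX oxidation of the secondary alcohol followed in the same flask by IBX dehydrogenation of ketone 18 through its enol; quaternary C6 leaves C4 as the only enolisable position, so the double bond can form only at C3=C4, the tertiary alcohol cannot be oxidised, and the near-neutral medium spares the C1 ester.

Step 12
Reactants: 19 enone
Product: 20 C3-methyl C4=C5 trimethylsilyl enol ether that also carries C9–OTMS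
Conditions: MeLi (6 equiv), CuI (3 equiv), Et2O/THF, −20 °C; then TMSCl (8 equiv), 19, −78 → 0 °C; Et3N, cold aq. NaHCO3
Reagents that add atoms: lithium dimethylcuprate, [Li+].C[Cu-]C; chlorotrimethylsilane, C[Si](C)(C)Cl
Why: TMSCl-accelerated conjugate addition of a Gilman cuprate to the unhindered C3 terminus, with the enolate trapped at once as its silyl enol ether so that it cannot attack the ester; the first equivalent of cuprate deprotonates O9–H and the alkoxide is silylated on warming, and the C3 configuration is irrelevant because the next step erases it.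

Step 13
Reactants: 20 bis-silylated enol ether
Product: 22 target CNP0111132.1, via trimethylsilyl ether 21 (not isolated)
Conditions: Pd(OAc)2 (1.1 equiv), MeCN, 23 °C; then 1 M aq. HCl, THF, 0 °C
Reagents that add atoms: none
Why: Saegusa–Ito oxidation: divalent palladium binds C4 of the silyl enol ether and β-hydride elimination, possible only toward C3–H, restores the enone now carrying the C3 methyl, after which brief dilute acid hydrolyses the tertiary trimethylsilyl ether 21 without touching ester, enone or any stereocentre.

Compound list
1 | (S)-Wieland–Miescher ketone | O=C1C=C2CCCC(=O)[C@@]2(C)CC1 | starting material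
2 | C5 β-hydroxy enone (4aS,5S) | O=C1C=C2CCC[C@H](O)[C@@]2(C)CC1 | intermediate
3 | C5 β-OTBS enone | O=C1C=C2CCC[C@H](O[Si](C)(C)C(C)(C)C)[C@@]2(C)CC1 | intermediate
4 | isopropylmagnesium chloride | CC(C)[Mg]Cl | starting material
5 | isopropylcerium dichloride | CC(C)[Ce](Cl)Cl | intermediate
6 | C9 β-hydroxy α-isopropyl allylic alcohol, C1=C10 | CC(C)[C@]1(O)CC[C@]2(C)[C@@H](O[Si](C)(C)C(C)(C)C)CCCC2=C1 | intermediate
7 | TMEDA-chelated C1,C10 β-osmate ester | CC(C)[C@]1(O)CC[C@]2(C)[C@@H](O[Si](C)(C)C(C)(C)C)CCC[C@]2(O3)[C@H]1O[Os]3(=O)=O.CN(C)CCN(C)C | intermediate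
8 | cis-decalin C1,C9,C10 β-triol | CC(C)[C@]1(O)CC[C@]2(C)[C@@H](O[Si](C)(C)C(C)(C)C)CCC[C@]2(O)[C@H]1O | intermediate
9 | C1,C9-diol C10 β-mesylate | CC(C)[C@]1(O)CC[C@]2(C)[C@@H](O[Si](C)(C)C(C)(C)C)CCC[C@]2(O)[C@H]1OS(C)(=O)=O | intermediate
10 | C9-OTES C1-hydroxy C10-mesylate (key-step precursor) | CC(C)[C@]1(O[Si](CC)(CC)CC)CC[C@]2(C)[C@@H](O[Si](C)(C)C(C)(C)C)CCC[C@]2(O)[C@H]1OS(C)(=O)=O | intermediate
11 | C1 O-chloro(ethyl)aluminium alkoxide of 10 | CC(C)[C@]1(O[Si](CC)(CC)CC)CC[C@]2(C)[C@@H](O[Si](C)(C)C(C)(C)C)CCC[C@]2(O[Al](Cl)CC)[C@H]1OS(C)(=O)=O | intermediate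
12 | trans-hydroazulen-1-one, C9-OTES | O=C1CCC[C@H](O[Si](C)(C)C(C)(C)C)[C@@]2(C)CC[C@@](O[Si](CC)(CC)CC)(C(C)C)[C@H]12 | intermediate
13 | trans-hydroazulen-1-one, free C9 carbinol (key-step product) | O=C1CCC[C@H](O[Si](C)(C)C(C)(C)C)[C@@]2(C)CC[C@@](O)(C(C)C)[C@H]12 | intermediate
14 | C1 α-ol, C9 β-ol diol | O[C@H]1CCC[C@H](O[Si](C)(C)C(C)(C)C)[C@@]2(C)CC[C@@](O)(C(C)C)[C@H]12 | intermediate
15 | 3,4-dimethoxybenzoyl chloride | COc1ccc(C(Cl)=O)cc1OC | starting material
16 | C1 veratrate, C5-OTBS | COc1ccc(C(=O)O[C@H]2CCC[C@H](O[Si](C)(C)C(C)(C)C)[C@@]3(C)CC[C@@](O)(C(C)C)[C@H]23)cc1OC | intermediate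
17 | C1 veratrate, C5 β-OH | COc1ccc(C(=O)O[C@H]2CCC[C@H](O)[C@@]3(C)CC[C@@](O)(C(C)C)[C@H]23)cc1OC | intermediate
18 | C1 veratrate, C5 ketone | COc1ccc(C(=O)O[C@H]2CCCC(=O)[C@@]3(C)CC[C@@](O)(C(C)C)[C@H]23)cc1OC | intermediate
19 | C1 veratrate, C3=C4 en-5-one | COc1ccc(C(=O)O[C@H]2CC=CC(=O)[C@@]3(C)CC[C@@](O)(C(C)C)[C@H]23)cc1OC | intermediate
20 | C3-methyl silyl enol ether, C9-OTMS | COc1ccc(C(=O)O[C@H]2CC(C)C=C(O[Si](C)(C)C)[C@@]3(C)CC[C@@](O[Si](C)(C)C)(C(C)C)[C@H]23)cc1OC | intermediate
21 | C9-OTMS ether of the target | COc1ccc(C(=O)O[C@H]2CC(C)=CC(=O)[C@@]3(C)CC[C@@](O[Si](C)(C)C)(C(C)C)[C@H]23)cc1OC | intermediate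
22 | CNP0111132.1 | COc1ccc(C(=O)O[C@H]2CC(C)=CC(=O)[C@@]3(C)CC[C@@](O)(C(C)C)[C@H]23)cc1OC | target

Total step count: 13. Longest linear sequence: 13 steps, from 1.

Steps most likely to fail

1. Step 7. Three processes may interfere:
- Ionisation may be slow because the sulfonate carbon sits between two C–O bonds.
- The Lewis acid may strip the silyl cap, after which C8 can shift.
- Material may leak through the minor chair, in which C2 shifts.

The fallback makes C6 a latent enolate carbon, so that weak base replaces the Lewis acid. It sets out from 9, so it also dispenses with the O9/O1 discrimination of step 6. Aqueous HF in MeCN removes the C5 silyl group to give the C1,C5,C9-triol C10-mesylate F1. DMP oxidises its only secondary hydroxyl to the C5-keto diol mesylate F2. DBU in toluene then triggers retro-aldol cleavage of C1–C6. The C6 enolate carbon still lies behind the C10–O bond and alkylates the now α-keto mesylate carbon across the ring with inversion. An unactivated C8 cannot follow under such mild base. This gives the hydroxy 1,5-dione F3. Me4NBH(OAc)3 reduces only the C1 ketone next to O9 to the keto diol F4. Acylation with 15 returns to the route at 18, which is then isolated and taken on with IBX.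

2. Step 4. Osmylation of an alkene flanked by two fully substituted carbons may be sluggish. Delivery may also slip to the α-face if the hydrogen bond cannot outweigh the angular methyl. The fallback installs the two oxygens one at a time by vanadium-directed epoxidation. It sets out from 6.
- VO(acac)2 and t-BuOOH give the C1,C10 β-epoxy alcohol F5.
- Diethylaluminium 2,2,6,6-tetramethylpiperidide removes a C2 hydrogen and isomerises the epoxide to the allylic diol F6 (C10 β-OH, C1=C2).
- A second VO(acac)2/t-BuOOH epoxidation, guided by the β-hydroxyls, gives the C1,C2 β-epoxy diol F7.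
- LiEt3BH opens F7 at C2 and returns to the route at 8.

3. Step 3. Facial selectivity at C9 may be poor, and the branched nucleophile may cause some β-hydride reduction. The fallback lets a neighbouring epoxide steer the addition instead of the remote methyl group. It sets out from 3. Weitz–Scheffer epoxidation (H2O2, NaOH, MeOH) should favour the β-epoxy ketone F8, the usual outcome for angularly methylated octalones. Isopropylcerium dichloride 5 then adds anti to the epoxide oxygen and gives the epoxy alcohol F5. This is carried through F6 and F7 as above and comes back to the route at 8.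

Further compounds
F1 | step 7 | C1,C5,C9-triol C10 β-mesylate cis-decalin | CC(C)[C@]1(O)CC[C@]2(C)[C@@H](O)CCC[C@]2(O)[C@H]1OS(C)(=O)=O
F2 | step 7 | C5-keto C1,C9-diol C10 β-mesylate | CC(C)[C@]1(O)CC[C@]2(C)C(=O)CCC[C@]2(O)[C@H]1OS(C)(=O)=O
F3 | step 7 | trans-hydroazulene-1,5-dione with free C9 carbinol | O=C1CCCC(=O)[C@@]2(C)CC[C@@](O)(C(C)C)[C@H]12
F4 | step 7 | C1 α-ol C5 ketone C9 carbinol | O[C@H]1CCCC(=O)[C@@]2(C)CC[C@@](O)(C(C)C)[C@H]12
F5 | step 4 | C1,C10 β-epoxide of 6 | CC(C)[C@]1(O)CC[C@]2(C)[C@@H](O[Si](C)(C)C(C)(C)C)CCC[C@]2(O3)[C@H]13
F6 | step 4 | C9,C10 β-diol with C1=C2 | CC(C)[C@]1(O)CC[C@]2(C)[C@@H](O[Si](C)(C)C(C)(C)C)CCC=C2[C@H]1O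
F7 | step 4 | C1,C2 β-epoxide of F6 | CC(C)[C@]1(O)CC[C@]2(C)[C@@H](O[Si](C)(C)C(C)(C)C)CC[C@H]3O[C@@]23[C@H]1O
F8 | step 3 | C1,C10 β-epoxy C9 ketone | O=C1CC[C@]2(C)[C@@H](O[Si](C)(C)C(C)(C)C)CCC[C@]2(O3)[C@H]13
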